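The north-east flask has neighbours that differ from it in the loading of precatalyst, and I want to know what that loading does to the intermediate left at the end.

    substrate → intermediate (k1 = 0.0021 min⁻¹)
    free catalyst + intermediate → free catalyst + target (k2 = 4.7 L mol⁻¹ min⁻¹)
    2 free catalyst → spent catalyst (k3 = 7.5 L mol⁻¹ min⁻¹)
    precatalyst ⇌ free catalyst (K4 = 2.3, k4 = 7.8 × 10⁻⁴ min⁻¹)

| setting | north-east | south | west | north-west |
|---|---|---|---|---|
| substrate | 0.15 M | 0.15 M | 0.15 M | 0.15 M |
| precatalyst | 0.025 mol% | 0.05 mol% | 0.1 mol% | 0.2 mol% |
| time | 25 h | 25 h | 25 h | 25 h |

- where a step has two of a species, its rate is k times that concentration squared, and two are used at each turn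
- "hardly changes" means that all values lie within two and a half points (for a concentration: within two and a half percent of the largest)
- run time (north-east): 25 h

- amount of intermediate at the end, in percent of the substrate charged for north-east, south, west, north-west, in this order
- the course of these numbers from the first flask to the last (falls all the way / falls, then rises / rises all the way / hardly changes / rises, then falls)

I turn the constants into times. The substrate has a half-life of 5.5 h, so by the end a share S = 95.7 % of it has become intermediate or target, in every flask.

By its exchange with precatalyst alone, free catalyst heads for a share f = 69.7 % of the charged catalyst c, with time constant τ = 14.9 h. Over a run of length t, that is worth a working time at full share of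

T = t − τ(1 − exp(−t/τ)) = 12.9 h.

At share f, the first half-life of free catalyst by its loss step alone is 42.5 h in north-east, longer than T, but 5.31 h in north-west, shorter than T.

The intermediate is drained pseudo-first-order, at d times the free catalyst, where d is the constant of the draining step, 4.7 L mol⁻¹ min⁻¹. The free catalyst itself wears out second-order with constant w = 7.5 L mol⁻¹ min⁻¹. Summing the drain over T gives

D = (d / 2w) · ln(1 + 2w f c T), which for north-west is 0.386.

I call D the drain number: the natural logarithm of the factor by which the catalyst shrinks the intermediate during the run. My reckoning for the end is then S·exp(−D):

north-east: D = 0.0830, intermediate 88.1 %
south: D = 0.148, intermediate 82.5 %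
west: D = 0.249, intermediate 74.6 %
north-west: D = 0.386, intermediate 65.1 %

So the row falls all the way, yet D grows 4.65 times while the loading grows 8.00 times. Is one number enough? Not quite: D lets the intermediate stand in full from the start, whereas it arrives over hours, so I expect my figures to come out a little low.

The forecast gives 89.2 %, 84.2 %, 76.8 % and 67.3 %, a course that falls all the way, on the grounds that “Second-order catalyst loss makes the drain grow less than proportionally with loading”.

The flasks give 89.0 %, 83.8 %, 76.0 % and 65.8 %: the course falls all the way.

Read back from north-west, ln(S/intermediate) is 0.375, beside my D of 0.386. The loss of free catalyst and the time allowed are, together, part of the reason that north-west still holds this much intermediate: with that loss taken away, north-west ends at 51.1 % intermediate instead of 65.8 %, and a tenfold time takes it to 15.1 %. For north-east at the tenfold time, D is 0.588, which gives 55.5 % intermediate, and the flask holds 48.2 % after 250 h.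

The constants used here were chosen freely; the flask was simulated.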